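**Plan**

- Retrosynthesis: with four tert-butyl blocking groups placed on rings B and B'' and three benzyl ethers on rings A and A'', the biflavanone is cut at C3–C3'' and at O1–C2 and O1''–C2''. This opens rings C and C'' and leaves two 2'-hydroxychalcones.
- Enabling feature: rings B and B'' are 4-hydroxyphenyl groups on C2 and C2'', next to C3 and C3''. In the open chalcone each phenol is conjugated through C2=C3, so its phenoxyl radical carries spin at C3; once C3–C3'' exists, C2 is a quinone methide carbon placed for six-membered closure by the ring A hydroxyl that becomes O1.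
- Forward: each acetophenone is benzylated, condensed with MOM-protected 3,5-di-tert-butyl-4-hydroxybenzaldehyde and freed of the MOM group. The two chalcones are oxidised together (C3–C3''), rings C and C'' close in the same operation, and hydrogenolysis followed by retro-Friedel–Crafts dealkylation uncovers the five phenols.
- Stereochemistry: C3 and C3'' arise in the radical combination (like and unlike isomers, separated on silica); C2 and C2'' arise in the thermodynamically controlled trans ring closure. The dimer is racemic, and the 2S,3R,2''S,3''R enantiomer is taken by separation on a chiral phase in the last step.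

Key step: step 8

Remark: flavanone numbering is used (unprimed atoms for the 7-oxygenated half, double-primed for the 5,7-dioxygenated half). The dimeric compounds before the last step are racemic; their names carry relative descriptors and their SMILES show the enantiomer that leads to the target.

**Route**

Step 1
Reactants: 1 3,5-di-tert-butyl-4-hydroxybenzaldehyde
Product: 2 3,5-di-tert-butyl-4-(methoxymethoxy)benzaldehyde
Conditions: NaH, DMF, 0 °C; then MOMCl, 0 °C to rt
Reagents that add atoms: chloromethyl methyl ether, COCCl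
Why: Williamson-type O-alkylation of the sodium phenolate with a small, very reactive α-chloro ether; the para carbon carries the formyl group, so the hindered phenolate can react only at oxygen, and the acetal removes the phenolate character that would deactivate the aldehyde in the aldol steps.

Step 2
Reactants: 3 2',4'-dihydroxyacetophenone
Product: 4 4'-benzyloxy-2'-hydroxyacetophenone
Conditions: BnBr (1.05 equiv), K2CO3, acetone, reflux
Reagents that add atoms: benzyl bromide, BrCc1ccccc1
Why: Williamson etherification in which the 2'-hydroxyl, hydrogen-bonded to the ketone, is far less nucleophilic than the 4'-hydroxyl, so only the latter is benzylated.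

Step 3
Reactants: 4 4'-benzyloxy-2'-hydroxyacetophenone; 2 3,5-di-tert-butyl-4-(methoxymethoxy)benzaldehyde
Product: 5 (E)-1-(4-benzyloxy-2-hydroxyphenyl)-3-[3,5-di-tert-butyl-4-(methoxymethoxy)phenyl]prop-2-en-1-one
Conditions: KOH (50% aq, excess), EtOH/THF, rt; then 1 M HCl to pH 6 at 0 °C
Reagents that add atoms: none
Why: Claisen–Schmidt condensation of the methyl ketone enolate with a non-enolisable aldehyde, followed by E1cB dehydration to the thermodynamically preferred (E)-enone; the MOM acetal is stable to base.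

Step 4
Reactants: 5 (E)-1-(4-benzyloxy-2-hydroxyphenyl)-3-[3,5-di-tert-butyl-4-(methoxymethoxy)phenyl]prop-2-en-1-one
Product: 6 (E)-1-(4-benzyloxy-2-hydroxyphenyl)-3-(3,5-di-tert-butyl-4-hydroxyphenyl)prop-2-en-1-one
Conditions: conc. HCl (cat.), MeOH/THF, rt
Reagents that add atoms: none
Why: acid-catalysed methanolysis of the phenolic MOM acetal, eased by relief of strain at the hindered oxygen, runs at room temperature where benzyl ethers survive and the chelated 2'-hydroxychalcone should not close to the flavanone.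

Step 5
Reactants: 7 2',4',6'-trihydroxyacetophenone (anhydrous)
Product: 8 2',4'-bis(benzyloxy)-6'-hydroxyacetophenone
Conditions: BnBr (2.1 equiv), K2CO3, DMF, rt
Reagents that add atoms: benzyl bromide, BrCc1ccccc1
Why: Williamson etherification with two equivalents of halide, after which the remaining hydroxyl is the one chelated to the carbonyl and stays free.

Step 6
Reactants: 8 2',4'-bis(benzyloxy)-6'-hydroxyacetophenone; 2 3,5-di-tert-butyl-4-(methoxymethoxy)benzaldehyde
Product: 9 (E)-1-[2,4-bis(benzyloxy)-6-hydroxyphenyl]-3-[3,5-di-tert-butyl-4-(methoxymethoxy)phenyl]prop-2-en-1-one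
Conditions: KOH (50% aq, excess), EtOH/THF, rt; then 1 M HCl to pH 6 at 0 °C
Reagents that add atoms: none
Why: Claisen–Schmidt condensation as in step 3, giving the (E)-enone; the chalcone phenoxide is the stable form in strong base and is isolated as the chalcone on cold neutralisation.

Step 7
Reactants: 9 (E)-1-[2,4-bis(benzyloxy)-6-hydroxyphenyl]-3-[3,5-di-tert-butyl-4-(methoxymethoxy)phenyl]prop-2-en-1-one
Product: 10 (E)-1-[2,4-bis(benzyloxy)-6-hydroxyphenyl]-3-(3,5-di-tert-butyl-4-hydroxyphenyl)prop-2-en-1-one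
Conditions: conc. HCl (cat.), MeOH/THF, 0 °C to rt
Reagents that add atoms: none
Why: acid-catalysed methanolysis of the MOM acetal as in step 4, kept cold and short because the 6'-alkoxy chalcone closes to its flavanone more readily under acid.

Step 8
Reactants: 6 (E)-1-(4-benzyloxy-2-hydroxyphenyl)-3-(3,5-di-tert-butyl-4-hydroxyphenyl)prop-2-en-1-one (3 equiv); 10 (E)-1-[2,4-bis(benzyloxy)-6-hydroxyphenyl]-3-(3,5-di-tert-butyl-4-hydroxyphenyl)prop-2-en-1-one (1 equiv)
Product: 12 rac-(2S*,3R*,2''S*,3''R*)-7,5'',7''-tris(benzyloxy)-2,2''-bis(3,5-di-tert-butyl-4-hydroxyphenyl)-[3,3''-bichromane]-4,4''-dione, via bis(quinone methide) 11 (not isolated)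
Conditions: Ag2O (2.2 equiv), CH2Cl2, argon, dark, rt; filtration through diatomaceous earth; then Et3N (0.5 equiv), 0 °C to rt; silica gel chromatography
Reagents that add atoms: none
Why: Proposed new method: Ag2O removes the phenolic hydrogen of each ring B, and because the oxygen and ortho carbons of the radical are shielded by tert-butyl groups the two phenoxyl radicals can combine only at the spin-bearing enone α-carbons, forming C3–C3'' and the bis(quinone methide) 11; the closest known reaction type is the oxidative 8–8 dimerisation of 3,5-di-tert-butyl-4-hydroxycinnamates and -stilbenes to bis(quinone methides), together with the 1,6-addition of phenols to para-quinone methides. With the silver filtered off, Et3N lets each chelated 2'-hydroxyl add to the quinone methide carbon of its own half, so ring C (O1–C2) and ring C'' (O1''–C2'') each close by a 6-exo-trig oxa-1,6-addition that re-aromatises ring B, in preference to the seven-membered closure across the new bond. C3 and C3'' are fixed in the radical combination, which has no facial bias and should give like and unlike pairings side by side; C2 and C2'' are fixed in the reversible ring closure, where the diequatorial trans arrangement of the aryl group and the C3 substituent is the thermodynamic outcome. Regioselectivity (8–8 over 8–5 or 8–O) is secured by the tert-butyl groups; cross- over homo-coupling is not secured, since both phenols have the same oxidation potential, and is met by a threefold excess of the cheaper chalcone 6 so that most of 10 is statistically paired with it; the like pairing is not secured either and is obtained by chromatography, the homodimers differing from 12 by one benzyloxy group and the unlike isomer being a diastereomer. The benzyl ethers keep rings A and A'' out of the oxidation, the oxidant is removed before any phenol is regenerated so that 12 is not re-oxidised, and the product is racemic.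

Step 9
Reactants: 12 rac-(2S*,3R*,2''S*,3''R*)-7,5'',7''-tris(benzyloxy)-2,2''-bis(3,5-di-tert-butyl-4-hydroxyphenyl)-[3,3''-bichromane]-4,4''-dione
Product: 13 rac-(2S*,3R*,2''S*,3''R*)-2,2''-bis(3,5-di-tert-butyl-4-hydroxyphenyl)-7,5'',7''-trihydroxy-[3,3''-bichromane]-4,4''-dione
Conditions: H2 (1 atm), 10% Pd/C, EtOAc/MeOH, rt
Reagents that add atoms: none
Why: heterogeneous catalytic hydrogenolysis of the three benzyl aryl ethers, as routinely used on benzylated flavanones; under one atmosphere in neutral solvent the ketones, the hindered phenols and the C2–O1 bonds should remain, and no stereocentre is touched.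

Step 10
Reactants: 13 rac-(2S*,3R*,2''S*,3''R*)-2,2''-bis(3,5-di-tert-butyl-4-hydroxyphenyl)-7,5'',7''-trihydroxy-[3,3''-bichromane]-4,4''-dione
Product: 14 rac-(2S*,3R*,2''S*,3''R*)-7,5'',7''-trihydroxy-2,2''-bis(4-hydroxyphenyl)-[3,3''-bichromane]-4,4''-dione
Conditions: AlCl3 (excess), toluene/MeNO2, rt to 50 °C; then cold 1 M HCl
Reagents that add atoms: none
Why: Lewis-acid retro-Friedel–Crafts transalkylation, in which ipso protonation of ring B releases each tert-butyl cation and the solvent toluene captures it; this is established for 2,6-di-tert-butylphenols, including ones that carry acid-sensitive 4-hydroxybenzylic ethers, and no bond to a stereocentre is broken.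

Step 11
Reactants: 14 rac-(2S*,3R*,2''S*,3''R*)-7,5'',7''-trihydroxy-2,2''-bis(4-hydroxyphenyl)-[3,3''-bichromane]-4,4''-dione
Product: 15 (2S,3R,2''S,3''R)-7,5'',7''-trihydroxy-2,2''-bis(4-hydroxyphenyl)-[3,3''-bichromane]-4,4''-dione (CNP0138443.1)
Conditions: preparative HPLC on immobilised amylose tris(3,5-dimethylphenylcarbamate), hexane/EtOH with 0.1% HCO2H, rt
Reagents that add atoms: none
Why: enantiomer separation on a polysaccharide carbamate chiral stationary phase, the standard resolution of flavanones; the 2S,3R,2''S,3''R enantiomer is to be identified by comparing its circular dichroism with the calculated spectrum, and nothing follows that could scramble it.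

**Compound list**

1 | 3,5-di-tert-butyl-4-hydroxybenzaldehyde | CC(C)(C)c1cc(C=O)cc(C(C)(C)C)c1O | starting material
2 | 3,5-di-tert-butyl-4-(methoxymethoxy)benzaldehyde | COCOc1c(C(C)(C)C)cc(C=O)cc1C(C)(C)C | intermediate
3 | 2',4'-dihydroxyacetophenone | CC(=O)c1ccc(O)cc1O | starting material
4 | 4'-benzyloxy-2'-hydroxyacetophenone | CC(=O)c1ccc(OCc2ccccc2)cc1O | intermediate
5 | (E)-1-(4-benzyloxy-2-hydroxyphenyl)-3-[3,5-di-tert-butyl-4-(methoxymethoxy)phenyl]prop-2-en-1-one | O=C(/C=C/c1cc(C(C)(C)C)c(OCOC)c(C(C)(C)C)c1)c1ccc(OCc2ccccc2)cc1O | intermediate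
6 | (E)-1-(4-benzyloxy-2-hydroxyphenyl)-3-(3,5-di-tert-butyl-4-hydroxyphenyl)prop-2-en-1-one | O=C(/C=C/c1cc(C(C)(C)C)c(O)c(C(C)(C)C)c1)c1ccc(OCc2ccccc2)cc1O | intermediate
7 | 2',4',6'-trihydroxyacetophenone | CC(=O)c1c(O)cc(O)cc1O | starting material
8 | 2',4'-bis(benzyloxy)-6'-hydroxyacetophenone | CC(=O)c1c(O)cc(OCc2ccccc2)cc1OCc1ccccc1 | intermediate
9 | (E)-1-[2,4-bis(benzyloxy)-6-hydroxyphenyl]-3-[3,5-di-tert-butyl-4-(methoxymethoxy)phenyl]prop-2-en-1-one | O=C(/C=C/c1cc(C(C)(C)C)c(OCOC)c(C(C)(C)C)c1)c1c(O)cc(OCc2ccccc2)cc1OCc1ccccc1 | intermediate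
10 | (E)-1-[2,4-bis(benzyloxy)-6-hydroxyphenyl]-3-(3,5-di-tert-butyl-4-hydroxyphenyl)prop-2-en-1-one | O=C(/C=C/c1cc(C(C)(C)C)c(O)c(C(C)(C)C)c1)c1c(O)cc(OCc2ccccc2)cc1OCc1ccccc1 | intermediate
11 | rac-(2S*,3S*)-1-(4-benzyloxy-2-hydroxyphenyl)-4-[2,4-bis(benzyloxy)-6-hydroxyphenyl]-2,3-bis[(3,5-di-tert-butyl-4-oxocyclohexa-2,5-dien-1-ylidene)methyl]butane-1,4-dione (racemate, enantiomer leading to the target shown; formed together with its unlike diastereomer) | O=C(c1ccc(OCc2ccccc2)cc1O)[C@@H](C=C1C=C(C(C)(C)C)C(=O)C(C(C)(C)C)=C1)[C@H](C=C1C=C(C(C)(C)C)C(=O)C(C(C)(C)C)=C1)C(=O)c1c(O)cc(OCc2ccccc2)cc1OCc1ccccc1 | intermediate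
12 | rac-(2S*,3R*,2''S*,3''R*)-7,5'',7''-tris(benzyloxy)-2,2''-bis(3,5-di-tert-butyl-4-hydroxyphenyl)-[3,3''-bichromane]-4,4''-dione (racemate, one enantiomer shown) | O=C1c2ccc(OCc3ccccc3)cc2O[C@H](c2cc(C(C)(C)C)c(O)c(C(C)(C)C)c2)[C@H]1[C@H]1C(=O)c2c(OCc3ccccc3)cc(OCc3ccccc3)cc2O[C@@H]1c1cc(C(C)(C)C)c(O)c(C(C)(C)C)c1 | intermediate
13 | rac-(2S*,3R*,2''S*,3''R*)-2,2''-bis(3,5-di-tert-butyl-4-hydroxyphenyl)-7,5'',7''-trihydroxy-[3,3''-bichromane]-4,4''-dione (racemate, one enantiomer shown) | O=C1c2ccc(O)cc2O[C@H](c2cc(C(C)(C)C)c(O)c(C(C)(C)C)c2)[C@H]1[C@H]1C(=O)c2c(O)cc(O)cc2O[C@@H]1c1cc(C(C)(C)C)c(O)c(C(C)(C)C)c1 | intermediate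
14 | rac-(2S*,3R*,2''S*,3''R*)-7,5'',7''-trihydroxy-2,2''-bis(4-hydroxyphenyl)-[3,3''-bichromane]-4,4''-dione (racemate, one enantiomer shown) | O=C1c2ccc(O)cc2O[C@H](c2ccc(O)cc2)[C@H]1[C@H]1C(=O)c2c(O)cc(O)cc2O[C@@H]1c1ccc(O)cc1 | intermediate
15 | (2S,3R,2''S,3''R)-7,5'',7''-trihydroxy-2,2''-bis(4-hydroxyphenyl)-[3,3''-bichromane]-4,4''-dione, both rings 2,3-trans | O=C1c2ccc(O)cc2O[C@H](c2ccc(O)cc2)[C@H]1[C@H]1C(=O)c2c(O)cc(O)cc2O[C@@H]1c1ccc(O)cc1 | target

Total step count: 11. Longest linear sequence: 7 steps (steps 5, 6, 7, 8, 9, 10, 11 from compound 7; equally steps 1, 6, 7, 8, 9, 10, 11 from compound 1).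

**Steps most likely to fail**

1. Step 8 (proposed new method).
- What may go wrong: the hindered radicals may persist without combining at carbon, or may pair mainly with their own kind. The quinone methides may tautomerise by loss of the acidic C3 proton instead of being trapped at C2. The pairing may fall mostly on the unlike side. Regenerated phenols may be oxidised further.
- Fallback (known chemistry): a silicon-tethered oxidative enolate heterocoupling, which forms the same C3–C3'' bond cross-selectively. It sets out from 5 and 9 and comes back to the route at 12.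
- Each chalcone is isomerised by oxa-Michael closure (NaOAc, EtOH, reflux) to its racemic flavanone: 7-benzyloxy-2-[3,5-di-tert-butyl-4-(methoxymethoxy)phenyl]chroman-4-one F1 and 5,7-bis(benzyloxy)-2-[3,5-di-tert-butyl-4-(methoxymethoxy)phenyl]chroman-4-one F2.
- The lithium enolate of F1 (LiN(iPr)2, THF, −78 °C) is added to excess iPr2SiCl2 to give 7-benzyloxy-4-[chloro(diisopropyl)silyloxy]-2-[3,5-di-tert-butyl-4-(methoxymethoxy)phenyl]-2H-chromene F3.
- After removal of the excess dichlorosilane, F3 is treated with the lithium enolate of F2 to give the unsymmetrical diisopropylsilylene bis(enol ether) F4. Two racemic diastereomers arise from the two racemic flavanones; the 2S*,2''S* one leads on.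
- Oxidation with (NH4)2Ce(NO3)6 and NaHCO3 in MeCN/EtCN at −20 °C joins C3 to C3'' within the tether, anti to each 2-aryl group. After chromatography this gives the rac-(2S*,3R*,2''S*,3''R*) bis(methoxymethyl) ether of 12 F5.
- HCl in MeOH/THF, as in step 4, removes both MOM groups and delivers 12.

2. Step 10.
- What may go wrong: Lewis-acid opening of ring C at the benzylic C2–O1 bond followed by enolisation would scramble C3 and C3''. Dealkylation may stop short. tert-Butyl cations may be transferred onto the electron-rich ring A''.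
- Fallback: the blocking groups are dispensed with and the tethered enolate coupling is run in the unblocked series. It sets out from 4 and 8 and comes back to the route at 14.
- Claisen–Schmidt condensation with 4-(benzyloxy)benzaldehyde (KOH, EtOH) gives (E)-1-(4-benzyloxy-2-hydroxyphenyl)-3-(4-benzyloxyphenyl)prop-2-en-1-one F6 and (E)-1-[2,4-bis(benzyloxy)-6-hydroxyphenyl]-3-(4-benzyloxyphenyl)prop-2-en-1-one F7.
- NaOAc in refluxing EtOH closes them to racemic 7-benzyloxy-2-(4-benzyloxyphenyl)chroman-4-one F8 and racemic 5,7-bis(benzyloxy)-2-(4-benzyloxyphenyl)chroman-4-one F9.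
- The lithium enolate of F8 and excess iPr2SiCl2 give 7-benzyloxy-2-(4-benzyloxyphenyl)-4-[chloro(diisopropyl)silyloxy]-2H-chromene F10, which with the lithium enolate of F9 gives the diisopropylsilylene bis(enol ether) F11.
- (NH4)2Ce(NO3)6 and NaHCO3 in MeCN/EtCN at −20 °C then give, after separation from the unlike isomer, the rac-(2S*,3R*,2''S*,3''R*) penta-O-benzyl ether of 14 F12.
- Hydrogenolysis (H2, Pd/C, EtOAc/MeOH) delivers 14.

3. Step 11.
- What may go wrong: the enantiomers of the free pentaphenol may not be separated on the chiral phase, or C2 may epimerise in the protic eluent through reversible opening of ring C.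
- Fallback: resolution through covalent diastereomers. It sets out from 14 and comes back to the route at 15.
- Acylation of the four non-chelated phenols with (1S)-camphanic chloride (pyridine, DMAP, CH2Cl2) gives two diastereomeric tetraesters.
- The (2S,3R,2''S,3''R)-configured 7,4',7'',4'''-tetrakis-O-[(1S)-camphanoyl] derivative of 15 F13 is separated by crystallisation or silica gel chromatography.
- Ammonolysis of the aryl esters (NH3, MeOH, 0 °C) delivers 15.

**Further compounds**

F1 | step 8 | rac-7-benzyloxy-2-[3,5-di-tert-butyl-4-(methoxymethoxy)phenyl]chroman-4-one | O=C1CC(c2cc(C(C)(C)C)c(OCOC)c(C(C)(C)C)c2)Oc2cc(OCc3ccccc3)ccc21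
F2 | step 8 | rac-5,7-bis(benzyloxy)-2-[3,5-di-tert-butyl-4-(methoxymethoxy)phenyl]chroman-4-one | O=C1CC(c2cc(C(C)(C)C)c(OCOC)c(C(C)(C)C)c2)Oc2cc(OCc3ccccc3)cc(OCc3ccccc3)c21
F3 | step 8 | rac-7-benzyloxy-4-[chloro(diisopropyl)silyloxy]-2-[3,5-di-tert-butyl-4-(methoxymethoxy)phenyl]-2H-chromene | CC(C)[Si](Cl)(C(C)C)OC1=CC(c2cc(C(C)(C)C)c(OCOC)c(C(C)(C)C)c2)Oc2cc(OCc3ccccc3)ccc21
F4 | step 8 | diisopropylsilylene bis(enol ether) of F1 and F2, (2S*,2''S*) diastereomer, racemic | CC(C)[Si](C(C)C)(OC1=C[C@@H](c2cc(C(C)(C)C)c(OCOC)c(C(C)(C)C)c2)Oc2cc(OCc3ccccc3)ccc21)OC1=C[C@@H](c2cc(C(C)(C)C)c(OCOC)c(C(C)(C)C)c2)Oc2cc(OCc3ccccc3)cc(OCc3ccccc3)c21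
F5 | step 8 | rac-(2S*,3R*,2''S*,3''R*)-7,5'',7''-tris(benzyloxy)-2,2''-bis[3,5-di-tert-butyl-4-(methoxymethoxy)phenyl]-[3,3''-bichromane]-4,4''-dione | O=C1c2ccc(OCc3ccccc3)cc2O[C@H](c2cc(C(C)(C)C)c(OCOC)c(C(C)(C)C)c2)[C@H]1[C@H]1C(=O)c2c(OCc3ccccc3)cc(OCc3ccccc3)cc2O[C@@H]1c1cc(C(C)(C)C)c(OCOC)c(C(C)(C)C)c1
F6 | step 10 | (E)-1-(4-benzyloxy-2-hydroxyphenyl)-3-(4-benzyloxyphenyl)prop-2-en-1-one | O=C(/C=C/c1ccc(OCc2ccccc2)cc1)c1ccc(OCc2ccccc2)cc1O
F7 | step 10 | (E)-1-[2,4-bis(benzyloxy)-6-hydroxyphenyl]-3-(4-benzyloxyphenyl)prop-2-en-1-one | O=C(/C=C/c1ccc(OCc2ccccc2)cc1)c1c(O)cc(OCc2ccccc2)cc1OCc1ccccc1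
F8 | step 10 | rac-7-benzyloxy-2-(4-benzyloxyphenyl)chroman-4-one | O=C1CC(c2ccc(OCc3ccccc3)cc2)Oc2cc(OCc3ccccc3)ccc21
F9 | step 10 | rac-5,7-bis(benzyloxy)-2-(4-benzyloxyphenyl)chroman-4-one | O=C1CC(c2ccc(OCc3ccccc3)cc2)Oc2cc(OCc3ccccc3)cc(OCc3ccccc3)c21
F10 | step 10 | rac-7-benzyloxy-2-(4-benzyloxyphenyl)-4-[chloro(diisopropyl)silyloxy]-2H-chromene | CC(C)[Si](Cl)(C(C)C)OC1=CC(c2ccc(OCc3ccccc3)cc2)Oc2cc(OCc3ccccc3)ccc21
F11 | step 10 | diisopropylsilylene bis(enol ether) of F8 and F9, (2S*,2''S*) diastereomer, racemic | CC(C)[Si](C(C)C)(OC1=C[C@@H](c2ccc(OCc3ccccc3)cc2)Oc2cc(OCc3ccccc3)ccc21)OC1=C[C@@H](c2ccc(OCc3ccccc3)cc2)Oc2cc(OCc3ccccc3)cc(OCc3ccccc3)c21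
F12 | step 10 | rac-(2S*,3R*,2''S*,3''R*)-7,5'',7''-tris(benzyloxy)-2,2''-bis(4-benzyloxyphenyl)-[3,3''-bichromane]-4,4''-dione | O=C1c2ccc(OCc3ccccc3)cc2O[C@H](c2ccc(OCc3ccccc3)cc2)[C@H]1[C@H]1C(=O)c2c(OCc3ccccc3)cc(OCc3ccccc3)cc2O[C@@H]1c1ccc(OCc3ccccc3)cc1
F13 | step 11 | (2S,3R,2''S,3''R)-5''-hydroxy-2,2''-bis(4-hydroxyphenyl)-[3,3''-bichromane]-4,4''-dione 7,4',7'',4'''-tetrakis[(1S,4R)-4,7,7-trimethyl-3-oxo-2-oxabicyclo[2.2.1]heptane-1-carboxylate] | O=C1c2ccc(OC(=O)[C@@]34CC[C@@](C)(C(=O)O3)C4(C)C)cc2O[C@H](c2ccc(OC(=O)[C@@]34CC[C@@](C)(C(=O)O3)C4(C)C)cc2)[C@H]1[C@H]1C(=O)c2c(O)cc(OC(=O)[C@@]34CC[C@@](C)(C(=O)O3)C4(C)C)cc2O[C@@H]1c1ccc(OC(=O)[C@@]34CC[C@@](C)(C(=O)O3)C4(C)C)cc1
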